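The route rests on the C1–C2 bond of the cyclopentane, which joins the two adjacent methyl-bearing quaternary carbons (C1 carries the enone carbonyl, C2 the CH2 of the keto side chain). An Ireland–Claisen ring contraction of a nine-membered (Z)-allylic lactone with an α-methyl, an alkene methyl and an (R)-methyl carbinol makes this bond, closes the five-membered ring and sets both quaternary centres by relay from the carbinol carbon. It leaves a cis carboxyl (later the enone) and an (E)-propenyl group (later the keto side chain). The lactone comes from a B-alkyl Suzuki coupling and lactonisation; a cis-fused δ-lactone then carries the core through arene attachment and enone installation.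

Key step: step 6

Remark: the nine-membered lactone is carried as both α-epimers because that carbon becomes trigonal in the key step, the carbinol carbon made at the propargylation stage is carried as both epimers because it is oxidised at the end, and the silyl ketene acetal, although cis within the ring, is E by the sequence rules (O–Si outranks O–C).

Step 1
Reactants: 1 pent-3-yn-2-one
Product: 2 (2R)-pent-3-yn-2-ol
Conditions: RuCl[(R,R)-TsDPEN](p-cymene) (cat.), KOH (cat.), i-PrOH, rt
Reagents that add atoms: none
Why: Noyori asymmetric transfer hydrogenation of an alkynyl methyl ketone, in which the (R,R)-diamine ruthenium hydride differentiates the alkynyl and methyl groups, should set the (R)-carbinol that becomes the stereo-relaying centre of the lactone without touching the triple bond.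

Step 2
Reactants: 2 (2R)-pent-3-yn-2-ol
Product: 4 (2R,3Z)-4-iodopent-3-en-2-ol, via cyclic vinylalanate 3 (not isolated)
Conditions: NaAlH2(OCH2CH2OMe)2, THF, 0 °C to rt; EtOAc; then I2, −78 to 0 °C
Reagents that add atoms: iodine, II
Why: Hydroxyl-directed trans-hydroalumination of the propargylic alcohol puts hydride on the proximal and aluminium on the distal alkyne carbon inside a five-membered alkoxyalanate, and iodinolysis with retention should give the Z vinyl iodide with iodine cis to the untouched carbinol carbon.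

Step 3
Reactants: 5 ethyl 2-methylpent-4-enoate (racemic); 4 (2R,3Z)-4-iodopent-3-en-2-ol
Product: 7 ethyl (6Z,8R)-8-hydroxy-2,6-dimethylnon-6-enoate (both C2 epimers), via B-alkyl-9-BBN borane 6 (not isolated)
Conditions: 9-BBN, THF, 0 °C to rt; then 4, PdCl2(dppf) (cat.), AsPh3, Cs2CO3, DMF/H2O, rt
Reagents that add atoms: none
Why: Anti-Markovnikov hydroboration of the terminal alkene (ester inert to 9-BBN) followed by B-alkyl Suzuki–Miyaura coupling, which retains the vinyl iodide geometry and tolerates the free hydroxyl, should give the trisubstituted alkene with the chain cis to the carbinol carbon.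

Step 4
Reactants: 7 ethyl (6Z,8R)-8-hydroxy-2,6-dimethylnon-6-enoate
Product: 8 (6Z,8R)-8-hydroxy-2,6-dimethylnon-6-enoic acid (both C2 epimers)
Conditions: LiOH, THF/MeOH/H2O, rt; then 1 M HCl
Reagents that add atoms: lithium hydroxide, [Li+].[OH-]
Why: Ester saponification leaves the allylic alcohol, the Z alkene and the carbinol configuration unchanged, and the α-centre is of no consequence.

Step 5
Reactants: 8 (6Z,8R)-8-hydroxy-2,6-dimethylnon-6-enoic acid
Product: 10 (7Z,9R)-3,7,9-trimethyl-4,5,6,9-tetrahydro-3H-oxonin-2-one (both C3 epimers), via mixed anhydride 9 (not isolated)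
Conditions: 2-methyl-6-nitrobenzoic anhydride, DMAP, CH2Cl2, rt, slow addition at high dilution
Reagents that add atoms: none
Why: Shiina macrolactonisation activates the acid (not the alcohol, so C9 keeps its configuration) as a mixed anhydride that DMAP relays to the secondary allylic hydroxyl, and the Z alkene and the branching carbons lower the conformational cost of nine-membered ring closure.

Step 6
Reactants: 10 (7Z,9R)-3,7,9-trimethyl-4,5,6,9-tetrahydro-3H-oxonin-2-one
Product: 13 (1R,2R)-1,2-dimethyl-2-[(E)-prop-1-enyl]cyclopentane-1-carboxylic acid, via silyl ketene acetal 11 (not isolated), via silyl ester 12 (not isolated)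
Conditions: LiN(i-Pr)2, TBSCl, DMPU, THF, −78 °C to rt; PhMe, 105 °C; then 1 M HCl, THF, rt
Reagents that add atoms: none
Why: Deprotonation at C3 and O-silylation give the silyl ketene acetal 11, whose C3=C2–O1–C9–C8=C7 array undergoes a concerted suprafacial [3,3] shift (Ireland–Claisen rearrangement) that forms the C3–C7 bond as the allylic C9–O1 bond breaks; the closest known reactions are the ester-enolate Claisen ring contraction of medium-ring (Z)-alkenyl lactones to cis-2-alkenylcycloalkanecarboxylic acids and acyclic Ireland–Claisen constructions of vicinal quaternary carbons. The cyclopentane (C3–C4–C5–C6–C7) closes pericyclically, as a four-atom contraction of the nine-membered ring through the six-membered transition state, and the three-carbon tether can span C3 and C7 only if that transition state is a boat with the two ring-cis double bonds stacked. Because the ring fixes both the ketene acetal geometry (cis in the ring, E by the sequence rules) and the alkene geometry (Z), the boat places carboxyl and alkenyl cis, which sets the relative configuration of the two new quaternary centres. Their absolute configuration is relayed from C9: the (R)-carbinol methyl takes the outside position to avoid 1,3-allylic strain with the C6 methylene, so bonding occurs on the alkene face that gives (1R,2R) together with an (E)-propenyl group. The step needs cis over trans selectivity (secured by the ring-enforced boat) and outside-methyl over inside-methyl selectivity (secured by the Z ring alkene); any (Z)-propenyl isomer would carry the opposite ring configuration and is removed by chromatography before the alkene is cleaved.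

Step 7
Reactants: 13 (1R,2R)-1,2-dimethyl-2-[(E)-prop-1-enyl]cyclopentane-1-carboxylic acid
Product: 14 (1R,2S)-2-formyl-1,2-dimethylcyclopentane-1-carboxylic acid (in ring–chain equilibrium with its bicyclic hydroxy lactone)
Conditions: O3, CH2Cl2/MeOH, −78 °C; then Me2S, −78 °C to rt
Reagents that add atoms: ozone, [O-][O+]=O
Why: Ozonolysis with reductive work-up cleaves the only alkene to a neopentyl aldehyde that has no α-hydrogen and so cannot epimerise, the C2 descriptor changing only through the priority rules.

Step 8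
Reactants: 14 (1R,2S)-2-formyl-1,2-dimethylcyclopentane-1-carboxylic acid
Product: 16 (1R,2R)-1,2-dimethyl-2-(2-oxoethyl)cyclopentane-1-carboxylic acid (in equilibrium with its six-membered hydroxy lactone), via enol ether 15 (not isolated)
Conditions: Ph3P(CH2OMe)Cl, KOt-Bu (excess), THF, 0 °C to rt; then 2 M HCl, THF, rt
Reagents that add atoms: (methoxymethyl)triphenylphosphonium chloride, COC[P+](c1ccccc1)(c1ccccc1)c1ccccc1.[Cl-]; water, O
Why: Wittig methoxymethylenation of the base-opened carboxylate aldehyde by the small non-stabilised ylide, followed by acid hydrolysis of the enol ether, should give the one-carbon homologated aldehyde with no stereocentre involved.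

Step 9
Reactants: 16 (1R,2R)-1,2-dimethyl-2-(2-oxoethyl)cyclopentane-1-carboxylic acid
Product: 18 (4aR,7aR)-4a,7a-dimethyl-3-(prop-2-yn-1-yl)hexahydrocyclopenta[c]pyran-1(3H)-one (both C3 epimers), via hydroxy acid 17 (not isolated)
Conditions: Zn, HC≡CCH2Br, THF/sat. aq. NH4Cl, 0 °C to rt; then TsOH (cat.), PhMe, rt
Reagents that add atoms: propargyl bromide, C#CCBr
Why: Barbier propargylation through the allenylzinc species gives the homopropargylic alcohol, which the cis carboxyl captures as a δ-lactone with Thorpe–Ingold assistance from the two quaternary carbons, the new carbinol centre being uncontrolled and erased later by oxidation.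

Step 10
Reactants: 19 4-methoxy-3-methylphenol
Product: 20 (4-methoxy-3-methylphenoxy)tri(propan-2-yl)silane
Conditions: TIPSCl, imidazole, DMF, rt
Reagents that add atoms: chlorotri(propan-2-yl)silane, CC(C)[Si](Cl)(C(C)C)C(C)C
Why: Silylation of the phenol gives a bulky ether that survives organolithium, organoaluminium and palladium chemistry and does not direct metalation.

Step 11
Reactants: 20 (4-methoxy-3-methylphenoxy)tri(propan-2-yl)silane
Product: 22 [2-methoxy-3-methyl-5-(triisopropylsilyloxy)phenyl]methanol, via aryllithium 21 (not isolated)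
Conditions: s-BuLi, TMEDA, THF, −78 °C; then (CH2O)n, −78 °C to rt; H2O
Reagents that add atoms: formaldehyde (as paraformaldehyde), C=O
Why: Directed ortho-metalation by the methoxy group at its only free ortho position, with the bulky silyl ether shielding the two positions next to it, gives an aryllithium that is trapped by formaldehyde as the benzylic alcohol.

Step 12
Reactants: 22 [2-methoxy-3-methyl-5-(triisopropylsilyloxy)phenyl]methanol
Product: 23 [3-(bromomethyl)-4-methoxy-5-methylphenoxy]tri(propan-2-yl)silane
Conditions: CBr4, PPh3, CH2Cl2, 0 °C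
Reagents that add atoms: tetrabromomethane, BrC(Br)(Br)Br
Why: Appel bromination converts the benzylic alcohol into the bromide under neutral conditions that spare the aryl silyl ether.

Step 13
Reactants: 18 (4aR,7aR)-4a,7a-dimethyl-3-(prop-2-yn-1-yl)hexahydrocyclopenta[c]pyran-1(3H)-one; 23 [3-(bromomethyl)-4-methoxy-5-methylphenoxy]tri(propan-2-yl)silane
Product: 25 (4aR,7aR)-3-{(2E)-4-[2-methoxy-3-methyl-5-(triisopropylsilyloxy)phenyl]-2-methylbut-2-en-1-yl}-4a,7a-dimethylhexahydrocyclopenta[c]pyran-1(3H)-one (both C3 epimers), via alkenylalane 24 (not isolated)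
Conditions: AlMe3, Cp2ZrCl2 (cat.), H2O (substoichiometric), CH2Cl2, −23 °C; excess AlMe3 removed in vacuo; then 23, Pd(PPh3)4 (cat.), THF, rt
Reagents that add atoms: trimethylaluminium, C[Al](C)C
Why: Negishi zirconium-catalysed syn carboalumination of the terminal alkyne, water-accelerated so that it runs cold where AlMe3 should not attack the hindered lactone, places methyl on the internal carbon and aluminium cis to it, and palladium-catalysed cross-coupling of the alkenylalane with the benzylic bromide proceeds with retention to give the E trisubstituted alkene.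

Step 14
Reactants: 26 2-methylbut-3-yn-2-ol
Product: 27 triethyl[(2-methylbut-3-yn-2-yl)oxy]silane
Conditions: TESOTf, 2,6-lutidine, CH2Cl2, 0 °C
Reagents that add atoms: triethylsilyl trifluoromethanesulfonate, CC[Si](CC)(CC)OS(=O)(=O)C(F)(F)F
Why: Silylation of the tertiary alcohol with the reactive silyl triflate masks the hydroxyl for the organometallic steps and stays removable by fluoride at the end.

Step 15
Reactants: 27 triethyl[(2-methylbut-3-yn-2-yl)oxy]silane
Product: 29 triethyl{[(3E)-4-iodo-2-methylbut-3-en-2-yl]oxy}silane, via alkenylzirconocene 28 (not isolated)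
Conditions: Cp2Zr(H)Cl, CH2Cl2, rt; then I2, 0 °C
Reagents that add atoms: iodine, II
Why: Hydrozirconation adds Zr–H syn across the terminal alkyne with zirconium on the terminal carbon, and iodinolysis with retention gives the E vinyl iodide.

Step 16
Reactants: 29 triethyl{[(3E)-4-iodo-2-methylbut-3-en-2-yl]oxy}silane; 25 the coupled lactone
Product: 31 (2E)-1-[(1R,2R)-2-{(4E)-2-hydroxy-6-[2-methoxy-3-methyl-5-(triisopropylsilyloxy)phenyl]-4-methylhex-4-en-1-yl}-1,2-dimethylcyclopentyl]-4-methyl-4-(triethylsilyloxy)pent-2-en-1-one (both carbinol epimers; in ring–chain equilibrium with its six-membered hemiketal), via alkenyllithium 30 (not isolated)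
Conditions: 29, t-BuLi (2 equiv), Et2O, −78 °C; then 25, THF, −78 °C; H2O
Reagents that add atoms: none
Why: Iodine–lithium exchange with retention of the E geometry and 1,2-addition of the alkenyllithium to the lactone carbonyl, which has no α-hydrogen to enolise, should give a lithium hemiketal that is stable at −78 °C and so resists a second addition, releasing the δ-hydroxy enone on quench.

Step 17
Reactants: 31 the δ-hydroxy enone
Product: 32 (2E)-1-[(1R,2R)-2-{(4E)-6-[2-methoxy-3-methyl-5-(triisopropylsilyloxy)phenyl]-4-methyl-2-oxohex-4-en-1-yl}-1,2-dimethylcyclopentyl]-4-methyl-4-(triethylsilyloxy)pent-2-en-1-one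
Conditions: Dess–Martin periodinane, NaHCO3, CH2Cl2, rt
Reagents that add atoms: none
Why: Dess–Martin oxidation converts the secondary carbinol of the open-chain tautomer (both epimers) into the ketone and drains the hemiketal by ring–chain equilibration, while both silyl ethers and the alkenes are inert and the bicarbonate buffer keeps the β,γ-unsaturated ketone out of conjugation.

Step 18
Reactants: 32 the bis-silylated dione
Product: 33 (2E)-4-hydroxy-1-{(1R,2R)-2-[(4E)-6-(5-hydroxy-2-methoxy-3-methylphenyl)-4-methyl-2-oxohex-4-en-1-yl]-1,2-dimethylcyclopentyl}-4-methylpent-2-en-1-one (CNP0305066.1)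
Conditions: Bu4NF, AcOH, THF, 0 °C to rt
Reagents that add atoms: none
Why: Fluoride desilylation buffered with acetic acid should cleave the aryl triisopropylsilyl ether and the tertiary triethylsilyl ether without base-induced migration of the β,γ-double bond or aldol and Michael reactions of the 1,5-dione, leaving the oxidation-sensitive phenol to be freed last.

Compound list
1 | pent-3-yn-2-one | CC#CC(C)=O | starting material
2 | (2R)-pent-3-yn-2-ol | C[C@@H](O)C#CC | intermediate
3 | sodium cyclic alkoxy(vinyl)alanate: five-membered ring O–Al–C(CH3)=CH–CH(CH3), two 2-methoxyethoxy groups on aluminium, (R) at the carbinol carbon | C[C@H]1O[Al-](OCCOC)(OCCOC)C(C)=C1.[Na+] | intermediate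
4 | (2R,3Z)-4-iodopent-3-en-2-ol | C[C@@H](O)/C=C(/C)I | intermediate
5 | ethyl 2-methylpent-4-enoate (racemic) | C=CCC(C)C(=O)OCC | starting material
6 | ethyl 5-(9-borabicyclo[3.3.1]nonan-9-yl)-2-methylpentanoate | CCOC(=O)C(C)CCCB1C2CCCC1CCC2 | intermediate
7 | ethyl (6Z,8R)-8-hydroxy-2,6-dimethylnon-6-enoate (both C2 epimers) | CCOC(=O)C(C)CCC/C(C)=C\[C@@H](C)O | intermediate
8 | (6Z,8R)-8-hydroxy-2,6-dimethylnon-6-enoic acid (both C2 epimers) | OC(=O)C(C)CCC/C(C)=C\[C@@H](C)O | intermediate
9 | mixed anhydride of 8 with 2-methyl-6-nitrobenzoic acid | Cc1cccc([N+](=O)[O-])c1C(=O)OC(=O)C(C)CCC/C(C)=C\[C@@H](C)O | intermediate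
10 | (7Z,9R)-3,7,9-trimethyl-4,5,6,9-tetrahydro-3H-oxonin-2-one (both C3 epimers) | C[C@H]1OC(=O)C(C)CCC/C(C)=C\1 | intermediate
11 | tert-butyldimethylsilyl ketene acetal of 10: (9R)-2-(tert-butyldimethylsilyloxy)-3,7,9-trimethyl-4,5,6,9-tetrahydrooxonine, C2=C3 and C7=C8 both cis within the ring | C[C@H]1O/C(O[Si](C)(C)C(C)(C)C)=C(C)\CCC/C(C)=C\1 | intermediate
12 | tert-butyldimethylsilyl (1R,2R)-1,2-dimethyl-2-[(E)-prop-1-enyl]cyclopentane-1-carboxylate | C/C=C/[C@@]1(C)CCC[C@@]1(C)C(=O)O[Si](C)(C)C(C)(C)C | intermediate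
13 | (1R,2R)-1,2-dimethyl-2-[(E)-prop-1-enyl]cyclopentane-1-carboxylic acid | C/C=C/[C@@]1(C)CCC[C@@]1(C)C(=O)O | intermediate
14 | (1R,2S)-2-formyl-1,2-dimethylcyclopentane-1-carboxylic acid (open tautomer drawn) | O=C[C@@]1(C)CCC[C@@]1(C)C(=O)O | intermediate
15 | (1R,2R)-2-(2-methoxyethenyl)-1,2-dimethylcyclopentane-1-carboxylic acid (E/Z mixture; potassium salt in the flask) | COC=C[C@@]1(C)CCC[C@@]1(C)C(=O)O | intermediate
16 | (1R,2R)-1,2-dimethyl-2-(2-oxoethyl)cyclopentane-1-carboxylic acid (open tautomer drawn) | O=CC[C@@]1(C)CCC[C@@]1(C)C(=O)O | intermediate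
17 | (1R,2R)-2-(2-hydroxypent-4-yn-1-yl)-1,2-dimethylcyclopentane-1-carboxylic acid (both carbinol epimers) | C#CCC(O)C[C@@]1(C)CCC[C@@]1(C)C(=O)O | intermediate
18 | (4aR,7aR)-4a,7a-dimethyl-3-(prop-2-yn-1-yl)hexahydrocyclopenta[c]pyran-1(3H)-one (both C3 epimers) | C#CCC1C[C@@]2(C)CCC[C@@]2(C)C(=O)O1 | intermediate
19 | 4-methoxy-3-methylphenol | COc1ccc(O)cc1C | starting material
20 | (4-methoxy-3-methylphenoxy)tri(propan-2-yl)silane | COc1ccc(O[Si](C(C)C)(C(C)C)C(C)C)cc1C | intermediate
21 | [2-methoxy-3-methyl-5-(triisopropylsilyloxy)phenyl]lithium | [Li]c1cc(O[Si](C(C)C)(C(C)C)C(C)C)cc(C)c1OC | intermediate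
22 | [2-methoxy-3-methyl-5-(triisopropylsilyloxy)phenyl]methanol | COc1c(C)cc(O[Si](C(C)C)(C(C)C)C(C)C)cc1CO | intermediate
23 | [3-(bromomethyl)-4-methoxy-5-methylphenoxy]tri(propan-2-yl)silane | COc1c(C)cc(O[Si](C(C)C)(C(C)C)C(C)C)cc1CBr | intermediate
24 | {(1E)-3-[(4aR,7aR)-4a,7a-dimethyl-1-oxohexahydrocyclopenta[c]pyran-3-yl]-2-methylprop-1-en-1-yl}(dimethyl)alane | C[Al](C)/C=C(\C)CC1C[C@@]2(C)CCC[C@@]2(C)C(=O)O1 | intermediate
25 | (4aR,7aR)-3-{(2E)-4-[2-methoxy-3-methyl-5-(triisopropylsilyloxy)phenyl]-2-methylbut-2-en-1-yl}-4a,7a-dimethylhexahydrocyclopenta[c]pyran-1(3H)-one (both C3 epimers) | COc1c(C)cc(O[Si](C(C)C)(C(C)C)C(C)C)cc1C/C=C(\C)CC1C[C@@]2(C)CCC[C@@]2(C)C(=O)O1 | intermediate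
26 | 2-methylbut-3-yn-2-ol | CC(C)(O)C#C | starting material
27 | triethyl[(2-methylbut-3-yn-2-yl)oxy]silane | CC[Si](CC)(CC)OC(C)(C)C#C | intermediate
28 | chlorobis(cyclopentadienyl)[(1E)-3-methyl-3-(triethylsilyloxy)but-1-en-1-yl]zirconium (cyclopentadienyl rings drawn σ-bonded) | CC[Si](CC)(CC)OC(C)(C)/C=C/[Zr](Cl)(C1C=CC=C1)C1C=CC=C1 | intermediate
29 | triethyl{[(3E)-4-iodo-2-methylbut-3-en-2-yl]oxy}silane | CC[Si](CC)(CC)OC(C)(C)/C=C/I | intermediate
30 | [(1E)-3-methyl-3-(triethylsilyloxy)but-1-en-1-yl]lithium | CC[Si](CC)(CC)OC(C)(C)/C=C/[Li] | intermediate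
31 | (2E)-1-[(1R,2R)-2-{(4E)-2-hydroxy-6-[2-methoxy-3-methyl-5-(triisopropylsilyloxy)phenyl]-4-methylhex-4-en-1-yl}-1,2-dimethylcyclopentyl]-4-methyl-4-(triethylsilyloxy)pent-2-en-1-one (both carbinol epimers; open tautomer drawn) | COc1c(C)cc(O[Si](C(C)C)(C(C)C)C(C)C)cc1C/C=C(\C)CC(O)C[C@@]1(C)CCC[C@@]1(C)C(=O)/C=C/C(C)(C)O[Si](CC)(CC)CC | intermediate
32 | (2E)-1-[(1R,2R)-2-{(4E)-6-[2-methoxy-3-methyl-5-(triisopropylsilyloxy)phenyl]-4-methyl-2-oxohex-4-en-1-yl}-1,2-dimethylcyclopentyl]-4-methyl-4-(triethylsilyloxy)pent-2-en-1-one | COc1c(C)cc(O[Si](C(C)C)(C(C)C)C(C)C)cc1C/C=C(\C)CC(=O)C[C@@]1(C)CCC[C@@]1(C)C(=O)/C=C/C(C)(C)O[Si](CC)(CC)CC | intermediate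
33 | (2E)-4-hydroxy-1-{(1R,2R)-2-[(4E)-6-(5-hydroxy-2-methoxy-3-methylphenyl)-4-methyl-2-oxohex-4-en-1-yl]-1,2-dimethylcyclopentyl}-4-methylpent-2-en-1-one (CNP0305066.1) | COc1c(C)cc(O)cc1C/C=C(\C)CC(=O)C[C@@]1(C)CCC[C@@]1(C)C(=O)/C=C/C(C)(C)O | target

Total step count: 18. Longest linear sequence: 13 steps (steps 1–9, 13, 16, 17, 18); steps 10–12 and 14–15 are side branches.

Steps most likely to fail

1. Step 6 (key step). The lactone enolate may fragment by β-elimination before it is silylated. The rearrangement may also be too slow at the doubly congested termini, so that desilylation or the inside-methyl and trans pathways erode yield and stereochemical purity. Fallback: the ring contraction would be run on the homologue lacking the C3 methyl (a trisubstituted ketene acetal, the well-precedented case), and the second quaternary centre would then be made by enolate methylation inside a cis-fused bicycle. Setting out from 4, Suzuki–Miyaura coupling with the 9-BBN adduct of ethyl pent-4-enoate, ethyl 5-(9-borabicyclo[3.3.1]nonan-9-yl)pentanoate F1, would give ethyl (6Z,8R)-8-hydroxy-6-methylnon-6-enoate F2. Saponification would give (6Z,8R)-8-hydroxy-6-methylnon-6-enoic acid F3, and lactonisation as in step 5 through the mixed anhydride F4 would give (7Z,9R)-7,9-dimethyl-4,5,6,9-tetrahydro-3H-oxonin-2-one F5. Enolisation and silylation to the silyl ketene acetal F6, rearrangement to the silyl ester F7 and hydrolysis would give (1R,2R)-2-methyl-2-[(E)-prop-1-enyl]cyclopentane-1-carboxylic acid F8. Ozonolysis would give (1R,2S)-2-formyl-2-methylcyclopentane-1-carboxylic acid F9, which MeOH/TsOH would close to the cis-fused pseudo-ester (3aS,6aR)-3-methoxy-3a-methylhexahydro-1H-cyclopenta[c]furan-1-one F10. Its lithium enolate (LiN(i-Pr)2, THF, −78 °C) with MeI would give (3aS,6aR)-3-methoxy-3a,6a-dimethylhexahydro-1H-cyclopenta[c]furan-1-one F11. The new methyl is forced cis to the angular methyl because a trans-fused bicyclo[3.3.0] lactone is not accessible. Aqueous HCl in THF would hydrolyse the pseudo-ester and return to the route at 14.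

2. Step 5. Intermolecular acylation (diolide and oligomer formation) may outrun the strained nine-membered closure. Fallback: the ring would be closed by C–C instead of C–O bond formation. Setting out from 4, esterification with 2-methylpent-4-enoic acid (DCC, DMAP) would give (2R,3Z)-4-iodopent-3-en-2-yl 2-methylpent-4-enoate F12. Hydroboration with 9-BBN would give (2R,3Z)-4-iodopent-3-en-2-yl 5-(9-borabicyclo[3.3.1]nonan-9-yl)-2-methylpentanoate F13. Intramolecular B-alkyl Suzuki–Miyaura coupling (PdCl2(dppf), AsPh3, Cs2CO3, high dilution) would form the C6–C7 bond with retention of the alkene geometry and return to the route at 10.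

3. Step 13. Methyl transfer from aluminium to the lactone carbonyl, Lewis-acid ring opening, or sequestration of the alane by the carbonyl may stall the carboalumination. Fallback: the coupling would be run on a carbonyl-free substrate and the lactone rebuilt afterwards. Setting out from 18, LiAlH4 would give 1-[(1R,2R)-2-(hydroxymethyl)-1,2-dimethylcyclopentyl]pent-4-yn-2-ol F14. Carboalumination with excess AlMe3 and Cp2ZrCl2 (hydroxyls tolerated as aluminium alkoxides) would give the alkenylalane F15, and cross-coupling with 23 under Pd(PPh3)4 would give (4E)-1-[(1R,2R)-2-(hydroxymethyl)-1,2-dimethylcyclopentyl]-6-[2-methoxy-3-methyl-5-(triisopropylsilyloxy)phenyl]-4-methylhex-4-en-2-ol F16. TEMPO with PhI(OAc)2 would oxidise the primary alcohol to the aldehyde and its lactol on to the lactone, returning to the route at 25.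

Further compounds
F1 | step 6 | ethyl 5-(9-borabicyclo[3.3.1]nonan-9-yl)pentanoate | CCOC(=O)CCCCB1C2CCCC1CCC2
F2 | step 6 | ethyl (6Z,8R)-8-hydroxy-6-methylnon-6-enoate | CCOC(=O)CCCC/C(C)=C\[C@@H](C)O
F3 | step 6 | (6Z,8R)-8-hydroxy-6-methylnon-6-enoic acid | OC(=O)CCCC/C(C)=C\[C@@H](C)O
F4 | step 6 | mixed anhydride of F3 with 2-methyl-6-nitrobenzoic acid | Cc1cccc([N+](=O)[O-])c1C(=O)OC(=O)CCCC/C(C)=C\[C@@H](C)O
F5 | step 6 | (7Z,9R)-7,9-dimethyl-4,5,6,9-tetrahydro-3H-oxonin-2-one | C[C@H]1OC(=O)CCCC/C(C)=C\1
F6 | step 6 | tert-butyldimethylsilyl ketene acetal of F5 (both ring double bonds cis within the ring) | C[C@H]1O/C(O[Si](C)(C)C(C)(C)C)=C\CCC/C(C)=C\1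
F7 | step 6 | tert-butyldimethylsilyl (1R,2R)-2-methyl-2-[(E)-prop-1-enyl]cyclopentane-1-carboxylate | C/C=C/[C@@]1(C)CCC[C@H]1C(=O)O[Si](C)(C)C(C)(C)C
F8 | step 6 | (1R,2R)-2-methyl-2-[(E)-prop-1-enyl]cyclopentane-1-carboxylic acid | C/C=C/[C@@]1(C)CCC[C@H]1C(=O)O
F9 | step 6 | (1R,2S)-2-formyl-2-methylcyclopentane-1-carboxylic acid | O=C[C@@]1(C)CCC[C@H]1C(=O)O
F10 | step 6 | (3aS,6aR)-3-methoxy-3a-methylhexahydro-1H-cyclopenta[c]furan-1-one (both acetal epimers) | COC3[C@@]1(C)CCC[C@H]1C(=O)O3
F11 | step 6 | (3aS,6aR)-3-methoxy-3a,6a-dimethylhexahydro-1H-cyclopenta[c]furan-1-one (both acetal epimers) | COC3[C@@]1(C)CCC[C@@]1(C)C(=O)O3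
F12 | step 5 | (2R,3Z)-4-iodopent-3-en-2-yl 2-methylpent-4-enoate | C[C@@H](OC(=O)C(C)CC=C)/C=C(/C)I
F13 | step 5 | (2R,3Z)-4-iodopent-3-en-2-yl 5-(9-borabicyclo[3.3.1]nonan-9-yl)-2-methylpentanoate | C[C@@H](OC(=O)C(C)CCCB1C2CCCC1CCC2)/C=C(/C)I
F14 | step 13 | 1-[(1R,2R)-2-(hydroxymethyl)-1,2-dimethylcyclopentyl]pent-4-yn-2-ol | C#CCC(O)C[C@@]1(C)CCC[C@@]1(C)CO
F15 | step 13 | alkenyl(dimethyl)alane of F14 with both hydroxyls as dimethylaluminium alkoxides | C[Al](C)/C=C(\C)CC(O[Al](C)C)C[C@@]1(C)CCC[C@@]1(C)CO[Al](C)C
F16 | step 13 | (4E)-1-[(1R,2R)-2-(hydroxymethyl)-1,2-dimethylcyclopentyl]-6-[2-methoxy-3-methyl-5-(triisopropylsilyloxy)phenyl]-4-methylhex-4-en-2-ol | COc1c(C)cc(O[Si](C(C)C)(C(C)C)C(C)C)cc1C/C=C(\C)CC(O)C[C@@]1(C)CCC[C@@]1(C)CO
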